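The charges of the west and south-west runs stand 4.00 to one, yet at 2.50 h the target reads 10.0 % in the west run against 23.0 % in the south-west run, so the heavier charge holds the smaller share.

the same everywhere: gas 6.1 mM (held)

| run | substrate | remark | time |
|---|---|---|---|
| south-west | 6.5 mM | run made earlier |  |
| west | 26 mM | run made earlier |  |
| flask | 13 mM |  | 3.0 h |

| south-west: time / h | south-west: target / % | west: time / h | west: target / % |
|---|---|---|---|
| 0.167 | 1.2 | 0.200 | 0 |
| 0.500 | 4.1 | 0.333 | 0.6 |
| 0.833 | 7.3 | 0.500 | 2.5 |
| 1.33 | 12.5 | 0.833 | 4.5 |
| 2.00 | 19.6 | 1.33 | 5.9 |
| 2.50 | 23.0 | 2.50 | 10.0 |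

(readings scatter by 0.5 percentage points)

- percent here means substrate units held: one self-condensation product counts as two
- at the start none of reagent is dissolved
- reactions considered so far: substrate + reagent <-> target; 2 substrate -> self-condensation product; gas <-> reagent

1. amount of target in percent of the substrate charged, at 10 min, 50 min and 3.0 h

The flask's charge is the geometric mean of the other two, 13.0 mM, so my bench rule is to take the percent halfway on a log scale. At 2.50 h the readings give 0.659: this is the doubling factor, by which the percent of target shrinks for one doubling of charge at a fixed time, the square root of west over south-west. It is a reading and carries their scatter.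

I reckon the flask in two rounds, the second starting from the first answer and adding the late south-west gain, scaled by the same factor:

at 50 min: factor 0.785, target 5.73 %

at 2.50 h: target 15.2 %

at 3.0 h: added 2.2 percentage points, target 17.4 %

The border is the scatter. At 0.333 h the west reading is 1.20 times 0.5 points, and at 0.200 h it reads 0 %, so the root says nothing at 10 min. There I claim a value between 0 % and 1.2 %.

The forecast gives 0.7 %, 6 % and 18 %, on this ground: “the late slowdown at high loading fits substrate being lost to second-order self-condensation”. My figures stand a little lower than the forecast at 50 min and at 3.0 h.

The flask gives 0.518 %, 5.71 % and 17.0 %, within the forecast's margin.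

    substrate + reagent ⇌ target (K = 5200 M⁻¹, k = 0.929 M⁻¹ min⁻¹)
    2 substrate → self-condensation product (k = 1.09 M⁻¹ min⁻¹)
    gas ⇌ reagent, rate k3*(csat - [reagent]) (kL = 0.0243 min⁻¹)

In the flask at 0.658 h, substrate goes to the self-condensation product 4.0 times as fast as to target, counting the forward rate of the reversible step. At 3.00 h that ratio, a selectivity factor, stands at 0.55, and the flask then holds 72.8 % self-condensation product against 17.0 % target, with 10.1 % substrate left. The doubling factor, carried from the flask's 17.0 % to twice the charge, gives 11.2 %, and the simulated run with twice the substrate holds 10.4 %.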